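**Plan**
Ring numbering used below: C1 bears the exocyclic methylene, C2 and C3 are CH2, C4=C5 is the acrylate alkene (CO2H on C5), C6 is CH2, C7 carries the isovalerate, C9 the gem-dimethyl group and C11 the free hydroxyl; C7 and C11 are both S. The enabling feature is that C7 is homoallylic to the C4=C5 alkene (C7–C6–C5=C4), which is the retron of a carbonyl allylboration by a 2-(alkoxycarbonyl)allyl unit with boron on C4.
Retrosynthesis: take off the isovalerate and protecting groups, then cut the ring bond C6–C7 (alkene back to C5=C6, Bpin on C4, aldehyde at C7). The open chain is cut at C4–C5 (Morita–Baylis–Hillman reaction with tert-butyl acrylate), at C1–C11 (alkenyllithium plus Weinreb amide) and at C2–C3 (vinyl Grignard plus 2,3-dibromopropene); C7–C11 come from 3,3-dimethylglutaric anhydride.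
Forward: the C7–C11 amide is joined to the C1–C4 diene, the terminal alkene is turned into the C4 aldehyde, the acrylate is added, and acetate transposition and SN2′ borylation follow. The only ring, the eleven-membered carbocycle, closes at C6–C7 by intramolecular allylboration; acylation and two deprotections finish the route.
Stereochemistry: C11 comes from a Corey–Bakshi–Shibata reduction, a temporary boron-bearing centre at C4 from copper-catalysed enantioselective borylation, and C7 plus the ring-cis C4=C5 geometry from chirality transfer through the chair transition state of the allylboration.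

Key step: step 16

Assumption: the facial preference of the copper–QuinoxP* boryl complex toward 21 cannot be predicted with certainty; the ligand antipode that delivers the 3R boronate 22 is the one meant (the sense would be read from the carbinol obtained by oxidising a sample).

**Route**

Step 1
Reactants: 1 3,3-dimethylglutaric anhydride
Product: 3 4,4-dimethyloxan-2-one, via sodium 5-hydroxy-3,3-dimethylpentanoate 2 (not isolated)
Conditions: NaBH4, THF, 0 °C to rt; then 6 M HCl, rt
Reagents that add atoms: none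
Why: Borohydride reduction of one carbonyl of the symmetrical cyclic anhydride gives the hydroxy carboxylate, which lactonises on acidification (anhydride-to-lactone reduction), so the two ends of the C7–C11 unit become different.

Step 2
Reactants: 3 4,4-dimethyloxan-2-one
Product: 4 5-hydroxy-N-methoxy-N,3,3-trimethylpentanamide
Conditions: MeNH(OMe)·HCl, AlMe3, CH2Cl2, 0 °C to rt; aqueous potassium sodium tartrate work-up
Reagents that add atoms: N,O-dimethylhydroxylamine hydrochloride, CNOC.Cl
Why: Aluminium amide aminolysis of the lactone (Weinreb amide formation) opens the ring and leaves the future C7 hydroxyl free.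

Step 3
Reactants: 4 5-hydroxy-N-methoxy-N,3,3-trimethylpentanamide
Product: 5 N-methoxy-N,3,3-trimethyl-5-[(triethylsilyl)oxy]pentanamide
Conditions: TESCl, imidazole, CH2Cl2, 0 °C
Reagents that add atoms: chlorotriethylsilane, CC[Si](Cl)(CC)CC
Why: Standard silylation of a primary alcohol; the triethylsilyl ether is chosen because it can later be cleaved beside a secondary tert-butyldimethylsilyl ether.

Step 4
Reactants: 6 2,3-dibromopropene; 7 vinylmagnesium bromide
Product: 8 2-bromopenta-1,4-diene
Conditions: CuI (5 mol%), THF/Et2O, 0 °C to rt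
Reagents that add atoms: none
Why: Copper-catalysed allylic substitution of the allylic bromide by the vinyl Grignard reagent (SN2 and SN2′ attack give the same skipped diene) leaves the vinylic bromide untouched.

Step 5
Reactants: 8 2-bromopenta-1,4-diene; 5 N-methoxy-N,3,3-trimethyl-5-[(triethylsilyl)oxy]pentanamide
Product: 11 7,7-dimethyl-4-methylidene-9-[(triethylsilyl)oxy]non-1-en-5-one, via penta-1,4-dien-2-yllithium 9 (not isolated), via lithium hemiaminal adduct 10 (not isolated)
Conditions: 8, t-BuLi (2 equiv), Et2O, -78 °C; then 5, -78 °C; AcOH quench at -78 °C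
Reagents that add atoms: none
Why: Bromine–lithium exchange followed by acylation of the alkenyllithium with the Weinreb amide, whose chelated tetrahedral adduct prevents over-addition; exchange at -78 °C should outrun deprotonation of the doubly allylic CH2, and the acidic quench keeps the liberated amine from adding to the enone.

Step 6
Reactants: 11 7,7-dimethyl-4-methylidene-9-[(triethylsilyl)oxy]non-1-en-5-one
Product: 13 (5S)-7,7-dimethyl-4-methylidene-9-[(triethylsilyl)oxy]non-1-en-5-ol, via catechol borate ester 12 (not isolated)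
Conditions: (R)-2-methyl-CBS-oxazaborolidine (0.5 equiv), catecholborane, toluene, -78 °C; then MeOH, aqueous NaOH wash
Reagents that add atoms: none
Why: Corey–Bakshi–Shibata reduction in which the 1-substituted vinyl group acts as the large and the CH2 group as the small substituent, so the (R)-catalyst should give the 5S carbinol (ring C11, S); catecholborane at -78 °C does not hydroborate the alkenes.

Step 7
Reactants: 13 (5S)-7,7-dimethyl-4-methylidene-9-[(triethylsilyl)oxy]non-1-en-5-ol
Product: 14 (5S)-5-[(tert-butyldimethylsilyl)oxy]-7,7-dimethyl-4-methylidene-9-[(triethylsilyl)oxy]non-1-ene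
Conditions: TBSOTf, 2,6-lutidine, CH2Cl2, -78 °C
Reagents that add atoms: tert-butyldimethylsilyl triflate, CC(C)(C)[Si](C)(C)OS(=O)(=O)C(F)(F)F
Why: Silyl triflate silylation of the hindered secondary allylic alcohol at low temperature, under which the primary triethylsilyl ether is stable.

Step 8
Reactants: 14 (5S)-5-[(tert-butyldimethylsilyl)oxy]-7,7-dimethyl-4-methylidene-9-[(triethylsilyl)oxy]non-1-ene
Product: 16 (5S)-5-[(tert-butyldimethylsilyl)oxy]-7,7-dimethyl-4-methylidene-9-[(triethylsilyl)oxy]nonan-1-ol, via alkyldisiamylborane 15 (not isolated)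
Conditions: Sia2BH (from BH3·SMe2 and 2-methylbut-2-ene), THF, 0 °C; then NaOH, H2O2, 0 °C to rt
Reagents that add atoms: hydrogen peroxide, OO
Why: Anti-Markovnikov hydroboration–oxidation with a bulky dialkylborane, which adds to the monosubstituted terminal alkene far faster than to the 1,1-disubstituted alkene that is further shielded by the neighbouring silyloxy carbon.

Step 9
Reactants: 16 (5S)-5-[(tert-butyldimethylsilyl)oxy]-7,7-dimethyl-4-methylidene-9-[(triethylsilyl)oxy]nonan-1-ol
Product: 17 (5S)-5-[(tert-butyldimethylsilyl)oxy]-7,7-dimethyl-4-methylidene-9-[(triethylsilyl)oxy]nonanal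
Conditions: Dess–Martin periodinane, pyridine, CH2Cl2, 0 °C to rt
Reagents that add atoms: none
Why: Buffered Dess–Martin oxidation of a primary alcohol to the aldehyde without touching silyl ethers or alkenes.

Step 10
Reactants: 17 (5S)-5-[(tert-butyldimethylsilyl)oxy]-7,7-dimethyl-4-methylidene-9-[(triethylsilyl)oxy]nonanal; 18 tert-butyl acrylate
Product: 19 tert-butyl (3RS,7S)-7-[(tert-butyldimethylsilyl)oxy]-3-hydroxy-9,9-dimethyl-2,6-dimethylidene-11-[(triethylsilyl)oxy]undecanoate
Conditions: quinuclidine (0.5 equiv), MeOH (1 equiv), neat 18, rt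
Reagents that add atoms: none
Why: Morita–Baylis–Hillman reaction, with a nucleophilic amine and a protic additive to speed up the sluggish tert-butyl acrylate; the new carbinol centre forms unselectively, which does not matter because it is erased in step 12.

Step 11
Reactants: 19 tert-butyl (3RS,7S)-7-[(tert-butyldimethylsilyl)oxy]-3-hydroxy-9,9-dimethyl-2,6-dimethylidene-11-[(triethylsilyl)oxy]undecanoate
Product: 20 tert-butyl (3RS,7S)-3-acetoxy-7-[(tert-butyldimethylsilyl)oxy]-9,9-dimethyl-2,6-dimethylidene-11-[(triethylsilyl)oxy]undecanoate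
Conditions: Ac2O, pyridine, DMAP (cat.), CH2Cl2, 0 °C to rt
Reagents that add atoms: acetic anhydride, CC(=O)OC(C)=O
Why: DMAP-catalysed acetylation of the secondary allylic alcohol.

Step 12
Reactants: 20 tert-butyl (3RS,7S)-3-acetoxy-7-[(tert-butyldimethylsilyl)oxy]-9,9-dimethyl-2,6-dimethylidene-11-[(triethylsilyl)oxy]undecanoate
Product: 21 tert-butyl (2E,7S)-2-(acetoxymethyl)-7-[(tert-butyldimethylsilyl)oxy]-9,9-dimethyl-6-methylidene-11-[(triethylsilyl)oxy]undec-2-enoate
Conditions: DABCO (0.5 equiv), THF, 60 °C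
Reagents that add atoms: none
Why: Amine-mediated 1,3-transposition of the Morita–Baylis–Hillman acetate (SN2′ addition of DABCO, then return of acetate at the primary carbon) gives the thermodynamically favoured primary acetate with the chain trans to the ester; any 2Z isomer would be removed by chromatography.

Step 13
Reactants: 21 tert-butyl (2E,7S)-2-(acetoxymethyl)-7-[(tert-butyldimethylsilyl)oxy]-9,9-dimethyl-6-methylidene-11-[(triethylsilyl)oxy]undec-2-enoate
Product: 22 tert-butyl (3R,7S)-7-[(tert-butyldimethylsilyl)oxy]-9,9-dimethyl-2,6-dimethylidene-3-(4,4,5,5-tetramethyl-1,3,2-dioxaborolan-2-yl)-11-[(triethylsilyl)oxy]undecanoate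
Conditions: CuCl (10 mol%), QuinoxP* (11 mol%), B2pin2 (1.1 equiv), LiOtBu (1.1 equiv), THF, -20 to 0 °C
Reagents that add atoms: bis(pinacolato)diboron, CC1(C)OB(OC1(C)C)B1OC(C)(C)C(C)(C)O1
Why: Copper-catalysed enantioselective SN2′ allylic borylation, here borylcupration of the enoate at chain C3 (ring C4) followed by β-elimination of acetate from the copper enolate; the chiral bisphosphine–copper boryl selects the enoate face and sets C3 as R, and LiOtBu returns the copper acetate to the alkoxide.

Step 14
Reactants: 22 tert-butyl (3R,7S)-7-[(tert-butyldimethylsilyl)oxy]-9,9-dimethyl-2,6-dimethylidene-3-(4,4,5,5-tetramethyl-1,3,2-dioxaborolan-2-yl)-11-[(triethylsilyl)oxy]undecanoate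
Product: 23 tert-butyl (3R,7S)-7-[(tert-butyldimethylsilyl)oxy]-11-hydroxy-9,9-dimethyl-2,6-dimethylidene-3-(4,4,5,5-tetramethyl-1,3,2-dioxaborolan-2-yl)undecanoate
Conditions: PPTS (0.2 equiv), MeOH/CH2Cl2, 0 °C
Reagents that add atoms: none
Why: Mild acid-catalysed methanolysis cleaves the primary triethylsilyl ether much faster than the hindered secondary TBS ether, while the pinacol boronate and the tert-butyl ester are inert.

Step 15
Reactants: 23 tert-butyl (3R,7S)-7-[(tert-butyldimethylsilyl)oxy]-11-hydroxy-9,9-dimethyl-2,6-dimethylidene-3-(4,4,5,5-tetramethyl-1,3,2-dioxaborolan-2-yl)undecanoate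
Product: 24 tert-butyl (3R,7S)-7-[(tert-butyldimethylsilyl)oxy]-9,9-dimethyl-2,6-dimethylidene-11-oxo-3-(4,4,5,5-tetramethyl-1,3,2-dioxaborolan-2-yl)undecanoate
Conditions: Dess–Martin periodinane, pyridine, CH2Cl2, 0 °C
Reagents that add atoms: none
Why: Dess–Martin oxidation tolerates pinacol boronates, and the ester-deactivated allylboronate should not add to the new aldehyde at this temperature without a catalyst, so the seco aldehyde can be handled briefly.

Step 16
Reactants: 24 tert-butyl (3R,7S)-7-[(tert-butyldimethylsilyl)oxy]-9,9-dimethyl-2,6-dimethylidene-11-oxo-3-(4,4,5,5-tetramethyl-1,3,2-dioxaborolan-2-yl)undecanoate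
Product: 26 tert-butyl (1E,6S,10S)-6-[(tert-butyldimethylsilyl)oxy]-10-hydroxy-8,8-dimethyl-5-methylidenecycloundec-1-ene-1-carboxylate, via macrocyclic pinacol borate 25 (not isolated)
Conditions: (PhO)2P(O)OH (0.3 equiv), toluene, 40 °C, 24 added by syringe pump over 20 h (final 2 mM); aqueous NaHCO3 work-up
Reagents that add atoms: none
Why: Proposed new method: the phosphoric acid hydrogen-bonds to a boronate oxygen, boron binds the aldehyde oxygen and the terminal methylene C6 adds to C7 through a closed six-membered chair (B, O, C7, C6, C5, C4), so that C6–C7 forms while the alkene moves to C4=C5 and boron passes from C4 to O7. The closest known reactions are the chirality-transferring additions of α-substituted allylboronates and of acid-activated 2-(alkoxycarbonyl)allylboronates to aldehydes and the intramolecular allylborations that close five- to eight-membered rings; closing an eleven-membered carbocycle this way is new. The eleven-membered ring closes by this intramolecular C6-to-C7 addition, with the seven-atom tether C8–C3 bridging the equatorial position at C7 and the axial position at C4 of the chair, under pseudo-high dilution. C7 is set by chirality transfer from C4: with C3 axial (avoiding 1,2-allylic strain with the C5 ester and gauche contacts with the pinacolate, a preference that Brønsted-acid activation is known to keep) and C8 equatorial, the 4R boronate should give 7S, while C11 is a bystander. The step needs attack through C6 rather than C4, the ring-cis alkene (E by the CIP rules), the 7S configuration and cyclisation rather than oligomerisation; the closed transition state, the defined C4 centre with its axial chain and slow addition into dilute solution are meant to secure these, and the tert-butyl ester holds back lactonisation of the borate.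

Step 17
Reactants: 26 tert-butyl (1E,6S,10S)-6-[(tert-butyldimethylsilyl)oxy]-10-hydroxy-8,8-dimethyl-5-methylidenecycloundec-1-ene-1-carboxylate
Product: 27 tert-butyl (1E,6S,10S)-6-[(tert-butyldimethylsilyl)oxy]-8,8-dimethyl-5-methylidene-10-[(3-methylbutanoyl)oxy]cycloundec-1-ene-1-carboxylate
Conditions: isovaleric anhydride, Et3N, DMAP, CH2Cl2, rt
Reagents that add atoms: isovaleric anhydride, CC(C)CC(=O)OC(=O)CC(C)C
Why: DMAP-catalysed acylation of the secondary alcohol with retention at C7 (name C10).

Step 18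
Reactants: 27 tert-butyl (1E,6S,10S)-6-[(tert-butyldimethylsilyl)oxy]-8,8-dimethyl-5-methylidene-10-[(3-methylbutanoyl)oxy]cycloundec-1-ene-1-carboxylate
Product: 29 (1E,6S,10S)-6-[(tert-butyldimethylsilyl)oxy]-8,8-dimethyl-5-methylidene-10-[(3-methylbutanoyl)oxy]cycloundec-1-ene-1-carboxylic acid, via trimethylsilyl ester 28 (not isolated)
Conditions: TMSOTf, 2,6-lutidine, CH2Cl2, 0 °C; then pH 4 aqueous buffer
Reagents that add atoms: none
Why: Silyl triflate-mediated tert-butyl ester cleavage (O-silylation, loss of isobutene, hydrolysis of the silyl ester on work-up) under lutidine-buffered conditions that spare the isovalerate, the TBS ether and the alkenes.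

Step 19
Reactants: 29 (1E,6S,10S)-6-[(tert-butyldimethylsilyl)oxy]-8,8-dimethyl-5-methylidene-10-[(3-methylbutanoyl)oxy]cycloundec-1-ene-1-carboxylic acid
Product: 30 (1E,6S,10S)-6-hydroxy-8,8-dimethyl-5-methylidene-10-[(3-methylbutanoyl)oxy]cycloundec-1-ene-1-carboxylic acid
Conditions: HF·pyridine, pyridine, THF, 0 °C to rt
Reagents that add atoms: none
Why: Fluoride-mediated desilylation under buffered, weakly acidic conditions frees the C11 hydroxyl without hydrolysing or migrating the isovalerate.

**Compound list**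

1 | 3,3-dimethylglutaric anhydride | CC1(C)CC(=O)OC(=O)C1 | starting material
2 | sodium 5-hydroxy-3,3-dimethylpentanoate | [Na+].[O-]C(=O)CC(C)(C)CCO | intermediate (not isolated)
3 | 4,4-dimethyloxan-2-one | CC1(C)CCOC(=O)C1 | intermediate
4 | 5-hydroxy-N-methoxy-N,3,3-trimethylpentanamide | CON(C)C(=O)CC(C)(C)CCO | intermediate
5 | N-methoxy-N,3,3-trimethyl-5-[(triethylsilyl)oxy]pentanamide | CON(C)C(=O)CC(C)(C)CCO[Si](CC)(CC)CC | intermediate
6 | 2,3-dibromopropene | C=C(Br)CBr | starting material
7 | vinylmagnesium bromide | C=C[Mg]Br | starting material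
8 | 2-bromopenta-1,4-diene | C=CCC(Br)=C | intermediate
9 | penta-1,4-dien-2-yllithium | [Li]C(=C)CC=C | intermediate (not isolated)
10 | lithium hemiaminal adduct of 5 and 9 | CON(C)C(O[Li])(CC(C)(C)CCO[Si](CC)(CC)CC)C(=C)CC=C | intermediate (not isolated)
11 | 7,7-dimethyl-4-methylidene-9-[(triethylsilyl)oxy]non-1-en-5-one | C=CCC(=C)C(=O)CC(C)(C)CCO[Si](CC)(CC)CC | intermediate
12 | catechol borate ester of 13 | C=CCC(=C)[C@@H](OB1Oc2ccccc2O1)CC(C)(C)CCO[Si](CC)(CC)CC | intermediate (not isolated)
13 | (5S)-7,7-dimethyl-4-methylidene-9-[(triethylsilyl)oxy]non-1-en-5-ol | C=CCC(=C)[C@@H](O)CC(C)(C)CCO[Si](CC)(CC)CC | intermediate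
14 | (5S)-5-[(tert-butyldimethylsilyl)oxy]-7,7-dimethyl-4-methylidene-9-[(triethylsilyl)oxy]non-1-ene | C=CCC(=C)[C@@H](O[Si](C)(C)C(C)(C)C)CC(C)(C)CCO[Si](CC)(CC)CC | intermediate
15 | bis(3-methylbutan-2-yl)borane adduct at C1 of 14 (alkyldisiamylborane) | CC(C)C(C)B(CCCC(=C)[C@@H](O[Si](C)(C)C(C)(C)C)CC(C)(C)CCO[Si](CC)(CC)CC)C(C)C(C)C | intermediate (not isolated)
16 | (5S)-5-[(tert-butyldimethylsilyl)oxy]-7,7-dimethyl-4-methylidene-9-[(triethylsilyl)oxy]nonan-1-ol | OCCCC(=C)[C@@H](O[Si](C)(C)C(C)(C)C)CC(C)(C)CCO[Si](CC)(CC)CC | intermediate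
17 | (5S)-5-[(tert-butyldimethylsilyl)oxy]-7,7-dimethyl-4-methylidene-9-[(triethylsilyl)oxy]nonanal | O=CCCC(=C)[C@@H](O[Si](C)(C)C(C)(C)C)CC(C)(C)CCO[Si](CC)(CC)CC | intermediate
18 | tert-butyl acrylate | C=CC(=O)OC(C)(C)C | starting material
19 | tert-butyl (3RS,7S)-7-[(tert-butyldimethylsilyl)oxy]-3-hydroxy-9,9-dimethyl-2,6-dimethylidene-11-[(triethylsilyl)oxy]undecanoate | C=C(C(=O)OC(C)(C)C)C(O)CCC(=C)[C@@H](O[Si](C)(C)C(C)(C)C)CC(C)(C)CCO[Si](CC)(CC)CC | intermediate
20 | tert-butyl (3RS,7S)-3-acetoxy-7-[(tert-butyldimethylsilyl)oxy]-9,9-dimethyl-2,6-dimethylidene-11-[(triethylsilyl)oxy]undecanoate | C=C(C(=O)OC(C)(C)C)C(OC(C)=O)CCC(=C)[C@@H](O[Si](C)(C)C(C)(C)C)CC(C)(C)CCO[Si](CC)(CC)CC | intermediate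
21 | tert-butyl (2E,7S)-2-(acetoxymethyl)-7-[(tert-butyldimethylsilyl)oxy]-9,9-dimethyl-6-methylidene-11-[(triethylsilyl)oxy]undec-2-enoate | CC(=O)OC/C(=C\CCC(=C)[C@@H](O[Si](C)(C)C(C)(C)C)CC(C)(C)CCO[Si](CC)(CC)CC)C(=O)OC(C)(C)C | intermediate
22 | tert-butyl (3R,7S)-7-[(tert-butyldimethylsilyl)oxy]-9,9-dimethyl-2,6-dimethylidene-3-(4,4,5,5-tetramethyl-1,3,2-dioxaborolan-2-yl)-11-[(triethylsilyl)oxy]undecanoate | C=C(C(=O)OC(C)(C)C)[C@H](B1OC(C)(C)C(C)(C)O1)CCC(=C)[C@@H](O[Si](C)(C)C(C)(C)C)CC(C)(C)CCO[Si](CC)(CC)CC | intermediate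
23 | tert-butyl (3R,7S)-7-[(tert-butyldimethylsilyl)oxy]-11-hydroxy-9,9-dimethyl-2,6-dimethylidene-3-(4,4,5,5-tetramethyl-1,3,2-dioxaborolan-2-yl)undecanoate | C=C(C(=O)OC(C)(C)C)[C@H](B1OC(C)(C)C(C)(C)O1)CCC(=C)[C@@H](O[Si](C)(C)C(C)(C)C)CC(C)(C)CCO | intermediate
24 | tert-butyl (3R,7S)-7-[(tert-butyldimethylsilyl)oxy]-9,9-dimethyl-2,6-dimethylidene-11-oxo-3-(4,4,5,5-tetramethyl-1,3,2-dioxaborolan-2-yl)undecanoate (seco aldehyde) | C=C(C(=O)OC(C)(C)C)[C@H](B1OC(C)(C)C(C)(C)O1)CCC(=C)[C@@H](O[Si](C)(C)C(C)(C)C)CC(C)(C)CC=O | intermediate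
25 | pinacol borate of 26 at the C10 oxygen | C=C1CC/C=C(/C(=O)OC(C)(C)C)C[C@@H](OB2OC(C)(C)C(C)(C)O2)CC(C)(C)C[C@@H]1O[Si](C)(C)C(C)(C)C | intermediate (not isolated)
26 | tert-butyl (1E,6S,10S)-6-[(tert-butyldimethylsilyl)oxy]-10-hydroxy-8,8-dimethyl-5-methylidenecycloundec-1-ene-1-carboxylate | C=C1CC/C=C(/C(=O)OC(C)(C)C)C[C@@H](O)CC(C)(C)C[C@@H]1O[Si](C)(C)C(C)(C)C | intermediate
27 | tert-butyl (1E,6S,10S)-6-[(tert-butyldimethylsilyl)oxy]-8,8-dimethyl-5-methylidene-10-[(3-methylbutanoyl)oxy]cycloundec-1-ene-1-carboxylate | C=C1CC/C=C(/C(=O)OC(C)(C)C)C[C@@H](OC(=O)CC(C)C)CC(C)(C)C[C@@H]1O[Si](C)(C)C(C)(C)C | intermediate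
28 | trimethylsilyl ester of 29 | C=C1CC/C=C(/C(=O)O[Si](C)(C)C)C[C@@H](OC(=O)CC(C)C)CC(C)(C)C[C@@H]1O[Si](C)(C)C(C)(C)C | intermediate (not isolated)
29 | (1E,6S,10S)-6-[(tert-butyldimethylsilyl)oxy]-8,8-dimethyl-5-methylidene-10-[(3-methylbutanoyl)oxy]cycloundec-1-ene-1-carboxylic acid | C=C1CC/C=C(/C(=O)O)C[C@@H](OC(=O)CC(C)C)CC(C)(C)C[C@@H]1O[Si](C)(C)C(C)(C)C | intermediate
30 | (1E,6S,10S)-6-hydroxy-8,8-dimethyl-5-methylidene-10-[(3-methylbutanoyl)oxy]cycloundec-1-ene-1-carboxylic acid (CNP0400752.1) | C=C1CC/C=C(/C(=O)O)C[C@@H](OC(=O)CC(C)C)CC(C)(C)C[C@@H]1O | target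

**Step count and risks**

Total: 19 steps. Longest linear sequence: 18 steps (steps 1–3 and 5–19 from anhydride 1); step 4 is a one-step side branch.

Step 16 (proposed new method). Closure of the eleven-membered ring may be too slow for the ester-deactivated boronate, so intermolecular allylboration (oligomerisation) could take over. The reaction could also run through a chair with C8 axial or C3 equatorial, giving the wrong C7 configuration or the ring-trans alkene, and prolonged acid contact could start lactonisation. The fallback makes C6–C7 intermolecularly and closes the ring at C4=C5 with established reactions. It sets out from aldehyde 17. Wittig methylenation (Ph3PCH3Br, KN(SiMe3)2, THF) should give the terminal alkene (6S)-6-[(tert-butyldimethylsilyl)oxy]-8,8-dimethyl-5-methylidene-10-[(triethylsilyl)oxy]dec-1-ene F1. PPTS in MeOH would free the primary alcohol (5S)-5-[(tert-butyldimethylsilyl)oxy]-3,3-dimethyl-6-methylidenedec-9-en-1-ol F2. Iridium-catalysed transfer-hydrogenative 2-(alkoxycarbonyl)allylation of F2 with tert-butyl 2-{[(tert-butoxycarbonyl)oxy]methyl}prop-2-enoate ([Ir(cod)Cl]2, the SEGPHOS antipode that gives 4S, 4-chloro-3-nitrobenzoic acid, Cs2CO3, THF) would set C7 under catalyst control and give the hydroxy ester tert-butyl (4S,8S)-8-[(tert-butyldimethylsilyl)oxy]-4-hydroxy-6,6-dimethyl-2,9-dimethylidenetridec-12-enoate F3. Acylation with isovaleric anhydride (Et3N, DMAP) would give the isovalerate tert-butyl (4S,8S)-8-[(tert-butyldimethylsilyl)oxy]-6,6-dimethyl-2,9-dimethylidene-4-[(3-methylbutanoyl)oxy]tridec-12-enoate F4. Ring-closing metathesis of F4 with the second-generation Grubbs catalyst in dilute toluene would join C4 to C5 with loss of ethene and come back to the route at 27.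

Step 13. Facial selectivity of the borylcupration may be poor, catalyst turnover may stall with acetate as the leaving group, the product acrylate may be borylated a second time, or base may move the double bond into conjugation with boron. The fallback gives up catalyst control here and restores the C7 configuration at the ring stage. It sets out from 21. Borylation with an achiral catalyst (CuCl, Xantphos, LiOtBu, B2pin2) should give 22 together with its epimer tert-butyl (3S,7S)-7-[(tert-butyldimethylsilyl)oxy]-9,9-dimethyl-2,6-dimethylidene-3-(4,4,5,5-tetramethyl-1,3,2-dioxaborolan-2-yl)-11-[(triethylsilyl)oxy]undecanoate F5. The mixture would be taken through steps 14–16, the 3S series passing through the 3S alcohol F6, the 3S seco aldehyde F7 and the 10R pinacol borate F8 (not isolated) to the ring alcohol tert-butyl (1E,6S,10R)-6-[(tert-butyldimethylsilyl)oxy]-10-hydroxy-8,8-dimethyl-5-methylidenecycloundec-1-ene-1-carboxylate F9, which would be separated from 26. Alcohol 26 is acylated as in step 17, and F9 is esterified with isovaleric acid under Mitsunobu conditions (PPh3, DIAD, THF) with inversion at C7, so both series come back to the route at 27.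

Step 5. Proton transfer may turn the alkenyllithium into the pentadienyl anion before it is acylated, the 2-allyl enone may suffer double-bond migration into conjugation, or the liberated amine may add to the enone. The fallback avoids both the lithium reagent and the enone. It sets out from amide 5 (with bromide 8). Reduction with iBu2AlH at -78 °C should give the aldehyde 3,3-dimethyl-5-[(triethylsilyl)oxy]pentanal F10. An enantioselective Nozaki–Hiyama–Kishi coupling of F10 with 8 (CrCl2, catalytic NiCl2, chiral oxazoline–sulfonamide ligand, Et3N, THF) would form the C1–C11 bond and the carbinol centre in one operation and come back to the route at 13.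

**Further compounds**

F1 | step 16 | (6S)-6-[(tert-butyldimethylsilyl)oxy]-8,8-dimethyl-5-methylidene-10-[(triethylsilyl)oxy]dec-1-ene | C=CCCC(=C)[C@@H](O[Si](C)(C)C(C)(C)C)CC(C)(C)CCO[Si](CC)(CC)CC
F2 | step 16 | (5S)-5-[(tert-butyldimethylsilyl)oxy]-3,3-dimethyl-6-methylidenedec-9-en-1-ol | C=CCCC(=C)[C@@H](O[Si](C)(C)C(C)(C)C)CC(C)(C)CCO
F3 | step 16 | tert-butyl (4S,8S)-8-[(tert-butyldimethylsilyl)oxy]-4-hydroxy-6,6-dimethyl-2,9-dimethylidenetridec-12-enoate | C=CCCC(=C)[C@@H](O[Si](C)(C)C(C)(C)C)CC(C)(C)C[C@H](O)CC(=C)C(=O)OC(C)(C)C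
F4 | step 16 | tert-butyl (4S,8S)-8-[(tert-butyldimethylsilyl)oxy]-6,6-dimethyl-2,9-dimethylidene-4-[(3-methylbutanoyl)oxy]tridec-12-enoate | C=CCCC(=C)[C@@H](O[Si](C)(C)C(C)(C)C)CC(C)(C)C[C@H](OC(=O)CC(C)C)CC(=C)C(=O)OC(C)(C)C
F5 | step 13 | tert-butyl (3S,7S)-7-[(tert-butyldimethylsilyl)oxy]-9,9-dimethyl-2,6-dimethylidene-3-(4,4,5,5-tetramethyl-1,3,2-dioxaborolan-2-yl)-11-[(triethylsilyl)oxy]undecanoate | C=C(C(=O)OC(C)(C)C)[C@@H](B1OC(C)(C)C(C)(C)O1)CCC(=C)[C@@H](O[Si](C)(C)C(C)(C)C)CC(C)(C)CCO[Si](CC)(CC)CC
F6 | step 13 | tert-butyl (3S,7S)-7-[(tert-butyldimethylsilyl)oxy]-11-hydroxy-9,9-dimethyl-2,6-dimethylidene-3-(4,4,5,5-tetramethyl-1,3,2-dioxaborolan-2-yl)undecanoate | C=C(C(=O)OC(C)(C)C)[C@@H](B1OC(C)(C)C(C)(C)O1)CCC(=C)[C@@H](O[Si](C)(C)C(C)(C)C)CC(C)(C)CCO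
F7 | step 13 | tert-butyl (3S,7S)-7-[(tert-butyldimethylsilyl)oxy]-9,9-dimethyl-2,6-dimethylidene-11-oxo-3-(4,4,5,5-tetramethyl-1,3,2-dioxaborolan-2-yl)undecanoate | C=C(C(=O)OC(C)(C)C)[C@@H](B1OC(C)(C)C(C)(C)O1)CCC(=C)[C@@H](O[Si](C)(C)C(C)(C)C)CC(C)(C)CC=O
F8 | step 13 | pinacol borate of F9 at the C10 oxygen (not isolated) | C=C1CC/C=C(/C(=O)OC(C)(C)C)C[C@H](OB2OC(C)(C)C(C)(C)O2)CC(C)(C)C[C@@H]1O[Si](C)(C)C(C)(C)C
F9 | step 13 | tert-butyl (1E,6S,10R)-6-[(tert-butyldimethylsilyl)oxy]-10-hydroxy-8,8-dimethyl-5-methylidenecycloundec-1-ene-1-carboxylate | C=C1CC/C=C(/C(=O)OC(C)(C)C)C[C@H](O)CC(C)(C)C[C@@H]1O[Si](C)(C)C(C)(C)C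
F10 | step 5 | 3,3-dimethyl-5-[(triethylsilyl)oxy]pentanal | O=CCC(C)(C)CCO[Si](CC)(CC)CC
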